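**Plan**

Atom labels: C1 lactone C=O, C2 tertiary carbinol, C3 ring CH, C4 ring OCH2, C7 benzylic carbinol on C3. The enabling feature is that C7 and C3 are the formyl carbon and the γ-carbon of an aldehyde allylboration, and O7 can acylate at C1 to give an isomeric five-membered lactone (ring O7–C7–C3–C2–C1) with an exocyclic C2=CH2.
Retrosynthetic cuts, in order: the C1–O4 ester bond (traded for C1–O7 by acyl shift), the aryl–CH2 bond of the C2 benzyl group (aryl copper plus spiro-epoxide), the C2–O bond (epoxidation of C2=CH2), then C1–O7 and C3–C7 together (lactonising allylboration), the C–B bond (SN2' borylation) and the C2–C3 bond (Morita–Baylis–Hillman).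
Forward order: acrylate and silyloxyacetaldehyde give an allylic acetate and then the (E)-allylboronate; its addition to O-silylated vanillin joins the chain and closes the isomeric lactone; epoxidation and aryl transfer complete the skeleton; freeing O4 and moving the acyl group from O7 to O4 gives the ring of the target; desilylation ends the route.
Stereochemistry: the C3/C7 relative configuration comes from the boronate alkene geometry through a chair transition state and the absolute configuration from a chiral phosphoric acid; C2 comes from peroxide delivery to the face of the isomeric lactone opposite the cis CH2O arm and aryl group; the acyl shift touches no stereocentre.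

Key step: step 5

Remark: the sense of induction of the (R)-configured phosphoric acid (allyl transfer to the Re face of the aryl aldehyde) is carried over from allyl- and crotylboronate additions; if the ester-bearing boronate responded in the opposite sense, the (S)-acid would be used with nothing else changed.

**Route**

Step 1
Reactants: 1 vanillin
Product: 2 3-methoxy-4-(triisopropylsilyloxy)benzaldehyde
Conditions: TIPSCl, imidazole, DMF, rt
Reagents that add atoms: triisopropylsilyl chloride, CC(C)[Si](Cl)(C(C)C)C(C)C
Why: Imidazole-mediated O-silylation of the phenol; the TIPS ether is chosen because it should survive the basic peroxide, the Grignard reagent and mild acid used later and is removed last by fluoride.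

Step 2
Reactants: 3 (tert-butyldimethylsilyloxy)acetaldehyde; 4 methyl acrylate
Product: 5 methyl 4-(tert-butyldimethylsilyloxy)-3-hydroxy-2-methylenebutanoate (racemic)
Conditions: DABCO (0.5 equiv), methyl acrylate (3 equiv), MeOH, rt
Reagents that add atoms: none
Why: Morita–Baylis–Hillman reaction, in which the DABCO–acrylate zwitterion adds to the unhindered, inductively activated α-silyloxy aldehyde; the carbinol centre is racemic and is erased in step 4.

Step 3
Reactants: 5 methyl 4-(tert-butyldimethylsilyloxy)-3-hydroxy-2-methylenebutanoate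
Product: 6 methyl 3-acetoxy-4-(tert-butyldimethylsilyloxy)-2-methylenebutanoate (racemic)
Conditions: Ac2O, pyridine, DMAP (cat.), CH2Cl2, 0 °C
Reagents that add atoms: acetic anhydride, CC(=O)OC(C)=O
Why: DMAP-catalysed O-acetylation of the secondary allylic alcohol, which turns the hydroxyl into the leaving group for the allylic borylation.

Step 4
Reactants: 6 methyl 3-acetoxy-4-(tert-butyldimethylsilyloxy)-2-methylenebutanoate; 7 bis(pinacolato)diboron
Product: 8 methyl (E)-4-(tert-butyldimethylsilyloxy)-2-[(4,4,5,5-tetramethyl-1,3,2-dioxaborolan-2-yl)methyl]but-2-enoate (CH2OTBS cis to CH2B, trans to CO2Me)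
Conditions: CuCl (10 mol %), LiCl, KOAc, DMF, rt
Reagents that add atoms: none
Why: Copper-catalysed SN2' allylic borylation, in which a boryl-copper species adds to the acrylate terminus and acetate is expelled; as is usual for ester-bearing allylic acetates of this type, the trisubstituted alkene should form with the ester trans to the CH2OTBS group.

Step 5
Reactants: 2 3-methoxy-4-(triisopropylsilyloxy)benzaldehyde; 8 methyl (E)-4-(tert-butyldimethylsilyloxy)-2-[(4,4,5,5-tetramethyl-1,3,2-dioxaborolan-2-yl)methyl]but-2-enoate
Product: 10 (4R,5R)-4-[(tert-butyldimethylsilyloxy)methyl]-5-[3-methoxy-4-(triisopropylsilyloxy)phenyl]-3-methylenedihydrofuran-2(3H)-one (cis-4,5), via pinacol borate ester 9 (not isolated)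
Conditions: (R)-TRIP [(R)-3,3'-bis(2,4,6-triisopropylphenyl)-1,1'-binaphthyl-2,2'-diyl hydrogen phosphate] (10 mol %), 4 Å MS, toluene, 0 °C → rt; then PPTS (20 mol %), 45 °C
Reagents that add atoms: none
Why: The phosphoric acid hydrogen-bonds to a pinacol oxygen while the aldehyde oxygen binds boron, so the allyl group is passed on through a closed six-membered chair with the aryl group equatorial, and the C3–C7 bond forms with transposition of the double bond to C2=CH2. The closest known reactions are the chiral phosphoric acid-catalysed allyl- and crotylboration of aryl aldehydes with pinacol boronates and the thermal or Brønsted acid-promoted addition of 2-alkoxycarbonyl allylboronates to aldehydes that ends in α-methylene-γ-butyrolactones. The ring closes by 5-exo-trig acyl substitution, the borate oxygen on C7 attacking the methyl ester on C2 with loss of methoxy-Bpin. The relative configuration of C3 and C7 follows from the alkene geometry, since the CH2OTBS group cis to CH2B must sit axial in the chair, which gives the syn adduct and hence the lactone with CH2OTBS and aryl cis; the absolute configuration of both centres follows from the (R)-configured acid, which should open the Re face of the aldehyde (C7 R, C3 R). The step needs the catalysed path to outrun the racemic thermal one and needs C7 not to ionise on ring closure: the ester-deactivated boronate has a slow background reaction at or below room temperature, and the closure is driven by the weak acid PPTS instead of a sulfonic acid so that the electron-rich benzylic C–O bond is not broken and re-formed.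

Step 6
Reactants: 10 (4R,5R)-4-[(tert-butyldimethylsilyloxy)methyl]-5-[3-methoxy-4-(triisopropylsilyloxy)phenyl]-3-methylenedihydrofuran-2(3H)-one
Product: 11 (3R,6R,7R)-7-[(tert-butyldimethylsilyloxy)methyl]-6-[3-methoxy-4-(triisopropylsilyloxy)phenyl]-1,5-dioxaspiro[2.4]heptan-4-one (epoxide oxygen anti to CH2OTBS and aryl)
Conditions: t-BuOOH (in decane), DBU, CH2Cl2, 0 °C → rt
Reagents that add atoms: tert-butyl hydroperoxide, CC(C)(C)OO
Why: Weitz–Scheffer nucleophilic epoxidation, in which tert-butylperoxide adds to the exocyclic CH2 and the lactone enolate closes the oxirane on the peroxide oxygen held on the face opposite the cis CH2OTBS and aryl groups, which sets C2 with its oxygen anti to both.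

Step 7
Reactants: 12 4-bromo-2-methoxyphenol
Product: 13 (4-bromo-2-methoxyphenoxy)triisopropylsilane
Conditions: TIPSCl, imidazole, DMF, rt
Reagents that add atoms: triisopropylsilyl chloride, CC(C)[Si](Cl)(C(C)C)C(C)C
Why: Imidazole-mediated O-silylation of the phenol, which removes the acidic proton before the Grignard reagent is made and gives the second aryl ring the same protecting group as the first.

Step 8
Reactants: 11 (3R,6R,7R)-7-[(tert-butyldimethylsilyloxy)methyl]-6-[3-methoxy-4-(triisopropylsilyloxy)phenyl]-1,5-dioxaspiro[2.4]heptan-4-one; 13 (4-bromo-2-methoxyphenoxy)triisopropylsilane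
Product: 15 (3S,4R,5R)-4-[(tert-butyldimethylsilyloxy)methyl]-3-hydroxy-3-[3-methoxy-4-(triisopropylsilyloxy)benzyl]-5-[3-methoxy-4-(triisopropylsilyloxy)phenyl]dihydrofuran-2(3H)-one, via arylmagnesium bromide 14 (not isolated)
Conditions: 13, Mg, THF, rt; then CuI (20 mol %), 11, THF, −40 → −20 °C; aq NH4Cl
Reagents that add atoms: none
Why: Copper-catalysed Grignard opening of a 2,2-disubstituted glycidic ester, in which the aryl-copper species should attack the unhindered oxirane CH2 in SN2 fashion instead of the quaternary C2 or the lactone carbonyl, so that the C2–O bond and the C2 configuration are kept.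

Step 9
Reactants: 15 (3S,4R,5R)-4-[(tert-butyldimethylsilyloxy)methyl]-3-hydroxy-3-[3-methoxy-4-(triisopropylsilyloxy)benzyl]-5-[3-methoxy-4-(triisopropylsilyloxy)phenyl]dihydrofuran-2(3H)-one
Product: 16 (3S,4R,5R)-3-hydroxy-4-(hydroxymethyl)-3-[3-methoxy-4-(triisopropylsilyloxy)benzyl]-5-[3-methoxy-4-(triisopropylsilyloxy)phenyl]dihydrofuran-2(3H)-one
Conditions: PPTS, MeOH, rt
Reagents that add atoms: none
Why: Acid-catalysed methanolysis of a silyl ether, selective for the primary alkyl TBS group because aryl TIPS ethers are far more stable to mild acid in an alcohol.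

Step 10
Reactants: 16 (3S,4R,5R)-3-hydroxy-4-(hydroxymethyl)-3-[3-methoxy-4-(triisopropylsilyloxy)benzyl]-5-[3-methoxy-4-(triisopropylsilyloxy)phenyl]dihydrofuran-2(3H)-one
Product: 17 (3S,4R)-3-hydroxy-4-{(R)-hydroxy[3-methoxy-4-(triisopropylsilyloxy)phenyl]methyl}-3-[3-methoxy-4-(triisopropylsilyloxy)benzyl]dihydrofuran-2(3H)-one
Conditions: DBU (20 mol %), toluene, rt
Reagents that add atoms: none
Why: Base-catalysed translactonisation (intramolecular transesterification), in which the primary oxygen adds to the lactone carbonyl through a bicyclic tetrahedral intermediate and O7 is released; the equilibrium should favour the primary-oxygen lactone because the all-cis crowding of benzyl, CH2O and aryl groups on one ring is relieved, and no stereocentre is touched.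

Step 11
Reactants: 17 (3S,4R)-3-hydroxy-4-{(R)-hydroxy[3-methoxy-4-(triisopropylsilyloxy)phenyl]methyl}-3-[3-methoxy-4-(triisopropylsilyloxy)benzyl]dihydrofuran-2(3H)-one
Product: 18 (3S,4R)-3-hydroxy-4-[(R)-hydroxy(4-hydroxy-3-methoxyphenyl)methyl]-3-(4-hydroxy-3-methoxybenzyl)dihydrofuran-2(3H)-one (CNP0352022.1)
Conditions: TBAF, AcOH (1:1), THF, 0 °C
Reagents that add atoms: none
Why: Fluoride cleavage of the two aryl silyl ethers, buffered with acetic acid so that the p-hydroxybenzylic alcohol should neither ionise nor pass into a quinone methide.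

**Compound list**

1 | vanillin | COc1cc(C=O)ccc1O | starting material
2 | 3-methoxy-4-(triisopropylsilyloxy)benzaldehyde | COc1cc(C=O)ccc1O[Si](C(C)C)(C(C)C)C(C)C | intermediate
3 | (tert-butyldimethylsilyloxy)acetaldehyde | O=CCO[Si](C)(C)C(C)(C)C | starting material
4 | methyl acrylate | COC(=O)C=C | starting material
5 | methyl 4-(tert-butyldimethylsilyloxy)-3-hydroxy-2-methylenebutanoate (racemic) | COC(=O)C(=C)C(O)CO[Si](C)(C)C(C)(C)C | intermediate
6 | methyl 3-acetoxy-4-(tert-butyldimethylsilyloxy)-2-methylenebutanoate (racemic) | COC(=O)C(=C)C(OC(C)=O)CO[Si](C)(C)C(C)(C)C | intermediate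
7 | bis(pinacolato)diboron | CC1(C)OB(OC1(C)C)B1OC(C)(C)C(C)(C)O1 | starting material
8 | methyl (E)-4-(tert-butyldimethylsilyloxy)-2-[(4,4,5,5-tetramethyl-1,3,2-dioxaborolan-2-yl)methyl]but-2-enoate | COC(=O)/C(CB1OC(C)(C)C(C)(C)O1)=C/CO[Si](C)(C)C(C)(C)C | intermediate
9 | methyl (3R,4R)-3-[(tert-butyldimethylsilyloxy)methyl]-4-[3-methoxy-4-(triisopropylsilyloxy)phenyl]-2-methylene-4-[(4,4,5,5-tetramethyl-1,3,2-dioxaborolan-2-yl)oxy]butanoate | COC(=O)C(=C)[C@H](CO[Si](C)(C)C(C)(C)C)[C@@H](OB1OC(C)(C)C(C)(C)O1)c1ccc(O[Si](C(C)C)(C(C)C)C(C)C)c(OC)c1 | intermediate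
10 | (4R,5R)-4-[(tert-butyldimethylsilyloxy)methyl]-5-[3-methoxy-4-(triisopropylsilyloxy)phenyl]-3-methylenedihydrofuran-2(3H)-one | C=C1C(=O)O[C@@H](c2ccc(O[Si](C(C)C)(C(C)C)C(C)C)c(OC)c2)[C@H]1CO[Si](C)(C)C(C)(C)C | intermediate
11 | (3R,6R,7R)-7-[(tert-butyldimethylsilyloxy)methyl]-6-[3-methoxy-4-(triisopropylsilyloxy)phenyl]-1,5-dioxaspiro[2.4]heptan-4-one | O=C1O[C@@H](c2ccc(O[Si](C(C)C)(C(C)C)C(C)C)c(OC)c2)[C@@H](CO[Si](C)(C)C(C)(C)C)[C@@]12CO2 | intermediate
12 | 4-bromo-2-methoxyphenol | COc1cc(Br)ccc1O | starting material
13 | (4-bromo-2-methoxyphenoxy)triisopropylsilane | COc1cc(Br)ccc1O[Si](C(C)C)(C(C)C)C(C)C | intermediate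
14 | [3-methoxy-4-(triisopropylsilyloxy)phenyl]magnesium bromide | COc1cc([Mg]Br)ccc1O[Si](C(C)C)(C(C)C)C(C)C | intermediate
15 | (3S,4R,5R)-4-[(tert-butyldimethylsilyloxy)methyl]-3-hydroxy-3-[3-methoxy-4-(triisopropylsilyloxy)benzyl]-5-[3-methoxy-4-(triisopropylsilyloxy)phenyl]dihydrofuran-2(3H)-one | O=C1O[C@@H](c2ccc(O[Si](C(C)C)(C(C)C)C(C)C)c(OC)c2)[C@@H](CO[Si](C)(C)C(C)(C)C)[C@@]1(O)Cc3ccc(O[Si](C(C)C)(C(C)C)C(C)C)c(OC)c3 | intermediate
16 | (3S,4R,5R)-3-hydroxy-4-(hydroxymethyl)-3-[3-methoxy-4-(triisopropylsilyloxy)benzyl]-5-[3-methoxy-4-(triisopropylsilyloxy)phenyl]dihydrofuran-2(3H)-one | O=C1O[C@@H](c2ccc(O[Si](C(C)C)(C(C)C)C(C)C)c(OC)c2)[C@@H](CO)[C@@]1(O)Cc3ccc(O[Si](C(C)C)(C(C)C)C(C)C)c(OC)c3 | intermediate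
17 | (3S,4R)-3-hydroxy-4-{(R)-hydroxy[3-methoxy-4-(triisopropylsilyloxy)phenyl]methyl}-3-[3-methoxy-4-(triisopropylsilyloxy)benzyl]dihydrofuran-2(3H)-one | COc1cc(C[C@@]2(O)C(=O)OC[C@@H]2[C@@H](O)c2ccc(O[Si](C(C)C)(C(C)C)C(C)C)c(OC)c2)ccc1O[Si](C(C)C)(C(C)C)C(C)C | intermediate
18 | (3S,4R)-3-hydroxy-4-[(R)-hydroxy(4-hydroxy-3-methoxyphenyl)methyl]-3-(4-hydroxy-3-methoxybenzyl)dihydrofuran-2(3H)-one (CNP0352022.1) | COc1cc(C[C@@]2(O)C(=O)OC[C@@H]2[C@@H](O)c2ccc(O)c(OC)c2)ccc1O | target

**Step count and risks**

Total step count: 11. Longest linear sequence: 9 steps (steps 2, 3, 4, 5, 6, 8, 9, 10, 11, from 3 and 4).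

Steps most likely to fail:

Step 5. The ester-deactivated boronate may add too slowly to the electron-rich aldehyde under the phosphoric acid, so that the uncatalysed pathway lowers the enantiomeric purity, and partial ionisation at C7 during ring closure could erode the cis relation. The fallback moves the stereocontrol from the catalyst to boron and sets out from 8. Transesterification of 8 with diethanolamine in ether should give the diethanolamine complex of the allylboronic acid F1. Exchange with diisopropyl (S,S)-tartrate in ether/brine should give the tartrate allylboronate F2. Its boron is more Lewis acidic than that of a pinacol ester and should compensate for the deactivated allyl unit. By the established facial rule for tartrate allylboronates, the (S,S)-ester should deliver the allyl group to the Re face. Addition of F2 to 2 (4 Å MS, toluene, rt) should pass through the same chair to the tartrate borate ester F3, which PPTS closes to the lactone, so the route is rejoined at 10. Induction with aryl aldehydes is usually lower with this auxiliary, so enrichment of 10 by crystallisation or chiral-phase chromatography may be needed.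

Step 8. The Grignard reagent may attack the lactone carbonyl, or magnesium halide may open the oxirane with bromide, in competition with aryl transfer to CH2. The fallback changes the order of bond formation at C2, sets out from 10 and bypasses step 6. Copper-catalysed conjugate addition of 14 (CuI, THF, −40 °C) to the methylene lactone should give the α-benzyl lactone F4 as a mixture of C2 epimers, which does not matter. Deprotonation with KN(SiMe3)2 in THF at −78 °C should give the potassium enolate F5. 2-(Phenylsulfonyl)-3-phenyloxaziridine should hydroxylate F5 on the face opposite the cis CH2OTBS and aryl groups, so the route is rejoined at 15.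

Step 10. The acyl transfer may be slow because its tetrahedral intermediate is a strained bicycle, or it may stop at an equilibrium mixture. The fallback replaces reversible acyl transfer by an irreversible O-alkylation and sets out from 16. MsCl and Et3N (CH2Cl2, 0 °C) should sulfonylate only the primary hydroxyl and give the primary mesylate F6. LiOH in THF/H2O at 0 °C should open the benzylic lactone to the lithium carboxylate F7, whose carboxylate displaces the mesylate at C4 by 5-exo-tet SN2. This gives the primary-oxygen lactone with the configuration at C2, C3 and C7 unchanged, so the route is rejoined at 17.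

Further compounds
F1 | step 5 | diethanolamine complex of (E)-[4-(tert-butyldimethylsilyloxy)-2-(methoxycarbonyl)but-2-enyl]boronic acid | COC(=O)/C(C[B-]12OCC[NH+]1CCO2)=C/CO[Si](C)(C)C(C)(C)C
F2 | step 5 | diisopropyl (4S,5S)-2-[(E)-4-(tert-butyldimethylsilyloxy)-2-(methoxycarbonyl)but-2-enyl]-1,3,2-dioxaborolane-4,5-dicarboxylate | COC(=O)/C(CB1O[C@H](C(=O)OC(C)C)[C@@H](C(=O)OC(C)C)O1)=C/CO[Si](C)(C)C(C)(C)C
F3 | step 5 | tartrate borate ester of the syn homoallylic alcohol (tartrate analogue of 9) | COC(=O)C(=C)[C@H](CO[Si](C)(C)C(C)(C)C)[C@@H](OB1O[C@H](C(=O)OC(C)C)[C@@H](C(=O)OC(C)C)O1)c1ccc(O[Si](C(C)C)(C(C)C)C(C)C)c(OC)c1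
F4 | step 8 | (4R,5R)-4-[(tert-butyldimethylsilyloxy)methyl]-3-[3-methoxy-4-(triisopropylsilyloxy)benzyl]-5-[3-methoxy-4-(triisopropylsilyloxy)phenyl]dihydrofuran-2(3H)-one (C3 epimers) | O=C1O[C@@H](c2ccc(O[Si](C(C)C)(C(C)C)C(C)C)c(OC)c2)[C@@H](CO[Si](C)(C)C(C)(C)C)C1Cc3ccc(O[Si](C(C)C)(C(C)C)C(C)C)c(OC)c3
F5 | step 8 | potassium enolate of F4 | [K+].[O-]C1=C(Cc3ccc(O[Si](C(C)C)(C(C)C)C(C)C)c(OC)c3)[C@H](CO[Si](C)(C)C(C)(C)C)[C@H](c2ccc(O[Si](C(C)C)(C(C)C)C(C)C)c(OC)c2)O1
F6 | step 10 | primary methanesulfonate of 16 | O=C1O[C@@H](c2ccc(O[Si](C(C)C)(C(C)C)C(C)C)c(OC)c2)[C@@H](COS(C)(=O)=O)[C@@]1(O)Cc3ccc(O[Si](C(C)C)(C(C)C)C(C)C)c(OC)c3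
F7 | step 10 | lithium (2S,3R,4R)-2,4-dihydroxy-3-[(methylsulfonyloxy)methyl]-2-[3-methoxy-4-(triisopropylsilyloxy)benzyl]-4-[3-methoxy-4-(triisopropylsilyloxy)phenyl]butanoate | [Li+].[O-]C(=O)[C@](O)(Cc1ccc(O[Si](C(C)C)(C(C)C)C(C)C)c(OC)c1)[C@H](COS(C)(=O)=O)[C@@H](O)c2ccc(O[Si](C(C)C)(C(C)C)C(C)C)c(OC)c2
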